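## Retrosynthetic overview

1. Ring D (dihydropyranone) is made last. Cutting O1–C8a and C2–C3 gives benzaldehyde and the bis(silyloxy)diene of a tricyclic 2-acetyl-1,3-diketone. A chiral titanium catalyst sets C2.
2. Rings B (bicyclo[2.2.2]octene bridge) and C (tetrahydrofuran) are made together. Cutting C6–O, C5–C2'' and C8–C3'' gives prenol and 3,5-dimethylphloroacetophenone. One enantioselective oxidative dearomatisation/intramolecular Diels–Alder operation joins them and sets C5, C6, C8 and C2''.
3. The dearomatisation is run on the symmetric acetophenone, not on the flavanone. Its two methyl-bearing carbons are homotopic, so the C6/C8 regiochemical problem of the flavanone becomes a desymmetrisation.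
4. 3,5-Dimethylphloroacetophenone comes from double C-methylation of commercial phloroacetophenone (ring A is bought).
5. Ring order: A (bought), then B and C in one step, then D.

**Locants:** from compound 4 on, the core carries flavanone numbering (O1, C2, C3, C4, C4a, C5–C8, C8a). The prenol carbons are C1'' (OCH2), C2'' (CH) and C3'' (CMe2).

**Assumption:** the iodoarene enantiomer is chosen to deliver 6S, and the sense of induction in the aldol is taken as (S)-BINOL → 2S (Si-face attack on PhCHO, as this titanium complex shows with other carbon nucleophiles); both controllers are accessible in both mirror-image forms, so a reversed sense with BINOL only means using the antipode.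

## Route

Step 1
Reactants: 1 2',4',6'-trihydroxyacetophenone (phloroacetophenone, dried)
Product: 2 1-(2,4,6-trihydroxy-3,5-dimethylphenyl)ethan-1-one (3,5-dimethylphloroacetophenone)
Conditions: MeI (2.05 equiv, slow addition), NaOMe (2.2 equiv), MeOH, 0 °C to rt, 16 h; 1 M HCl; chromatography, then recrystallisation
Reagents that add atoms: iodomethane, CI
Why: This is the classical nuclear (C-)methylation of a phloroglucinolate, in which the hydrogen-bonded ambident anion in methanol attacks the soft electrophile MeI at its two free ring carbons and re-aromatises, and limiting MeI to two equivalents keeps the gem-dimethylated (dearomatised) by-products a separable minority; no stereocentre is formed.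

Step 2
Reactants: 2 3,5-dimethylphloroacetophenone; 3 prenol (3-methylbut-2-en-1-ol, 10 equiv)
Product: 5 (3R,3aR,6R,7aS)-4-acetyl-3a,5-dihydroxy-6,7a,8,8-tetramethyl-2,3,3a,6-tetrahydro-3,6-methanobenzofuran-7(7aH)-one, via o-quinol prenyl ether 4 (not isolated)
Conditions: C2-symmetric 2,2'-[(2-iodo-1,3-phenylene)bis(oxy)]bis(N-mesitylpropanamide) (1.1 equiv, enantiomer giving (6S)-4), mCPBA (1.05 equiv), AcOH (5 equiv), CH2Cl2, rt, 2 h (peracid test negative); this solution added over 1 h to 2 + 3 in CH2Cl2–MeNO2, −20 °C, 6 h; then PhMe, 80 °C, 12 h (CH2Cl2 distils off); iodoarene recovered on the column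
Reagents that add atoms: none
Why: Proposed new method: a phenolic OH of the time-averaged symmetric phenol 2 exchanges onto the chiral diacetoxy-λ3-iodane (trivalent iodine), whose hydrogen-bonded lactamide arms leave open only one of the enantiotopic faces of a methyl-bearing carbon, so prenol in large excess adds there as the iodoarene departs and fixes the 6S quaternary centre (the acyl-bearing carbon is too electron-poor to compete, and all tautomers lead to one constitution); the electron-poor chelated 2,4-dienone 4 then undergoes an intramolecular inverse-demand Diels–Alder reaction in which the short OCH2 tether forces the prenyl alkene onto the alkoxy face with C2'' bonding to C5 and C3'' to C8, so 5R, 8R and 2''R follow from 6S and rings B and C close together; the closest known reaction types are the racemic PhI(OAc)2/alkenol oxidative dearomatisation–IMDA tandem and the enantioselective Kita-type dearomatisations with lactamide iodoarenes, which use tethered nucleophiles.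

Step 3
Reactants: 5 tricyclic acetyl enol-dione
Product: 6 (3R,3aR,6R,7aS)-6,7a,8,8-tetramethyl-3a,5-bis(trimethylsilyloxy)-4-[1-(trimethylsilyloxy)ethenyl]-2,3,3a,6-tetrahydro-3,6-methanobenzofuran-7(7aH)-one
Conditions: TMSOTf (3.6 equiv), Et3N (5 equiv), Et2O, 0 °C to rt, 3 h; pentane, cold aq NaHCO3 wash, concentrate; used crude
Reagents that add atoms: trimethylsilyl trifluoromethanesulfonate (TMSOTf), C[Si](C)(C)OS(=O)(=O)C(F)(F)F
Why: Exhaustive silylation with TMSOTf/Et3N turns the enolised β-diketone into the cross-conjugated 1,3-bis(silyloxy)diene by loss of an acetyl CH3 proton (the only enolisable site, since C6 and C8 are quaternary and the C7 ketone cannot enolise) and caps the bridgehead tertiary alcohol at the same time; no stereocentre is touched.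

Step 4
Reactants: 6 tris-silyl diene; 7 benzaldehyde (2 equiv)
Product: 9 CNP0322161.1 (target; 2S,5R,6S,8R,2''R), via silylated aldol adduct 8 (not isolated)
Conditions: (S)-BINOL (20 mol %), Ti(OiPr)4 (20 mol %), 4 Å MS, THF, rt, 1 h; 7, then 6, −20 °C to rt, 16 h; then TFA, CH2Cl2, 0 °C, 1 h; aq NaHCO3
Reagents that add atoms: none
Why: This is a catalytic enantioselective vinylogous Mukaiyama aldol reaction (formal hetero-Diels–Alder) of a Chan-type bis(silyloxy)diene at its terminal CH2, in which the (S)-BINOL titanium complex exposes the Si face of PhCHO and the new centre is remote from the core (four bonds from C5), so the catalyst decides 2S, and TFA then strips the silyl groups and closes ring D by hemiketalisation at C8a and loss of water without breaking the C2–O bond, so 2S is retained.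

## Compound list

1 | 2',4',6'-trihydroxyacetophenone (phloroacetophenone) | CC(=O)c1c(O)cc(O)cc1O | starting material
2 | 1-(2,4,6-trihydroxy-3,5-dimethylphenyl)ethan-1-one | CC(=O)c1c(O)c(C)c(O)c(C)c1O | intermediate
3 | prenol (3-methylbut-2-en-1-ol) | CC(C)=CCO | starting material
4 | (6S)-4-acetyl-3,5-dihydroxy-2,6-dimethyl-6-[(3-methylbut-2-en-1-yl)oxy]cyclohexa-2,4-dien-1-one (o-quinol prenyl ether, not isolated) | CC(C)=CCO[C@]1(C)C(=O)C(C)=C(O)C(C(C)=O)=C1O | intermediate
5 | (3R,3aR,6R,7aS)-4-acetyl-3a,5-dihydroxy-6,7a,8,8-tetramethyl-2,3,3a,6-tetrahydro-3,6-methanobenzofuran-7(7aH)-one (flavanone locants 5R,6S,8R,2''R) | CC1(C)[C@@H]2CO[C@]3(C)C(=O)[C@@]1(C)C(O)=C(C(C)=O)[C@]23O | intermediate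
6 | (3R,3aR,6R,7aS)-6,7a,8,8-tetramethyl-3a,5-bis(trimethylsilyloxy)-4-[1-(trimethylsilyloxy)ethenyl]-2,3,3a,6-tetrahydro-3,6-methanobenzofuran-7(7aH)-one | CC1(C)[C@@H]2CO[C@]3(C)C(=O)[C@@]1(C)C(O[Si](C)(C)C)=C(C(=C)O[Si](C)(C)C)[C@]23O[Si](C)(C)C | intermediate
7 | benzaldehyde | O=Cc1ccccc1 | starting material
8 | (3R,3aR,6R,7aS)-6,7a,8,8-tetramethyl-4-[(3S)-3-phenyl-3-(trimethylsilyloxy)propanoyl]-3a,5-bis(trimethylsilyloxy)-2,3,3a,6-tetrahydro-3,6-methanobenzofuran-7(7aH)-one (not isolated) | CC1(C)[C@@H]2CO[C@]3(C)C(=O)[C@@]1(C)C(O[Si](C)(C)C)=C(C(=O)C[C@H](O[Si](C)(C)C)c1ccccc1)[C@]23O[Si](C)(C)C | intermediate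
9 | CNP0322161.1: (2S)-2-phenyl-2,3-dihydropyran-4-one fused at C4a=C8a to the core of 5, with 5-OH, 6-Me, 8-Me, C7 ketone, C6–O–C1''H2 ether and C5–C2''H–C3''Me2–C8 bridge; 2S,5R,6S,8R,2''R | CC1(C)[C@@H]2CO[C@]3(C)C(=O)[C@@]1(C)C1=C(C(=O)C[C@@H](c4ccccc4)O1)[C@]23O | target

## Step count and risks

Total step count: 4. Longest linear sequence: 4 (1 → 2 → 5 → 6 → 9).

**Step 2 (highest risk).**
- The nucleophile is untethered, so the ee may be low.
- Acetate or chlorobenzoate may capture the ring instead of prenol.
- The cycloaddition could run through the other dienone tautomer, bonding C7 and C4a.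
- Fallback (sets out from 2, comes back at 9): drop reagent control and run the same tandem with achiral PhI(OAc)2 and prenol. This gives 4 and 5 as racemates, that is, together with the mirror-image o-quinol ether F2 and the mirror-image tricycle F3. The racemate is silylated as in step 3, giving 6 plus the mirror-image tris-silyl diene F4, and then submitted to step 4. The titanium catalyst fixes 2S on both antipodes, so F4 passes through the core-inverted aldol adduct F5 to the core-inverted 2S diastereomer F6. F6 is a diastereomer of 9, not its enantiomer, and is removed by silica chromatography or crystallisation. The route is rejoined at 9 with a ceiling of 50 %.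

**Step 4.**
- The diene is hindered and may react slowly.
- The aldol adduct may eliminate to the cinnamoyl enol, whose reclosure would erode 2S.
- Fallback (sets out from 5, comes back at 9): build ring D without the phenyl group and add it afterwards. Compound 5 with t-BuOCH(NMe2)2 gives the enaminone F7. Brief TFA treatment closes it, with loss of the amine, to the fused 4H-pyran-4-one F8. Asymmetric conjugate addition of PhB(OH)2 (Pd(OCOCF3)2, (R)-t-BuPyOx, NH4PF6, H2O, ClCH2CH2Cl, 60 °C) then installs the phenyl group and 2S under ligand control and gives 9.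

**Step 1.**
- Methylation is statistical, so mono-, tri- and tetramethylated products lower the yield.
- Fallback (sets out from 1, comes back at 2): a double Mannich reaction (aq HCHO, morpholine, EtOH) cannot alkylate a ring carbon twice and gives the bis(morpholinomethyl)phloroacetophenone F1. Hydrogenolysis of both benzylic C–N bonds (H2, Pd/C, MeOH–AcOH) gives 2.

## Further compounds

F1 | step 1 | 1-[2,4,6-trihydroxy-3,5-bis(morpholin-4-ylmethyl)phenyl]ethan-1-one | CC(=O)c1c(O)c(CN2CCOCC2)c(O)c(CN2CCOCC2)c1O
F2 | step 2 | (6R)-4-acetyl-3,5-dihydroxy-2,6-dimethyl-6-[(3-methylbut-2-en-1-yl)oxy]cyclohexa-2,4-dien-1-one (enantiomer of 4) | CC(C)=CCO[C@@]1(C)C(=O)C(C)=C(O)C(C(C)=O)=C1O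
F3 | step 2 | (3S,3aS,6S,7aR) enantiomer of 5 | CC1(C)[C@H]2CO[C@@]3(C)C(=O)[C@]1(C)C(O)=C(C(C)=O)[C@@]23O
F4 | step 2 | (3S,3aS,6S,7aR) enantiomer of 6 | CC1(C)[C@H]2CO[C@@]3(C)C(=O)[C@]1(C)C(O[Si](C)(C)C)=C(C(=C)O[Si](C)(C)C)[C@@]23O[Si](C)(C)C
F5 | step 2 | aldol adduct with (3S) side chain on the (3S,3aS,6S,7aR) core (diastereomer of 8) | CC1(C)[C@H]2CO[C@@]3(C)C(=O)[C@]1(C)C(O[Si](C)(C)C)=C(C(=O)C[C@H](O[Si](C)(C)C)c1ccccc1)[C@@]23O[Si](C)(C)C
F6 | step 2 | (2S,5S,6R,8S,2''S) diastereomer of 9 | CC1(C)[C@H]2CO[C@@]3(C)C(=O)[C@]1(C)C1=C(C(=O)C[C@@H](c4ccccc4)O1)[C@@]23O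
F7 | step 4 | (3R,3aR,6R,7aS)-4-[(E)-3-(dimethylamino)prop-2-enoyl] analogue of 5 (enaminone) | CC1(C)[C@@H]2CO[C@]3(C)C(=O)[C@@]1(C)C(O)=C(C(=O)/C=C/N(C)C)[C@]23O
F8 | step 4 | 2-unsubstituted 4H-pyran-4-one fused at C4a=C8a to the core of 5 (5R,6S,8R,2''R) | CC1(C)[C@@H]2CO[C@]3(C)C(=O)[C@@]1(C)C1=C(C(=O)C=CO1)[C@]23O
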